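All runs are simulated with made-up constants; the scatter is artificial.

A straight line through the first reading is the trap: in the cedar run 18.3% of the substrate has reacted at 0.250 min, and that pace would finish it in 1.37 min, yet at 4.00 min the two products together stand at 87.2%.

| flask | left-handed substrate | right-handed substrate | reagent | racemization catalyst | remark | time |
|---|---|---|---|---|---|---|
| cedar | 0.80 M | 0.80 M | 2.4 M | 80 mM | run made earlier |  |
| elm | 0.80 M | 0.80 M | 2.4 M | 180 mM | run made earlier |  |
| flask | 0.80 M | 0.80 M | 2.40 M | 120 mM |  | 5.0 min |

- cedar (time / min: left-handed product / %, right-handed product / %): 0.250: 12.3, 6.0; 0.833: 29.3, 19.0; 1.33: 38.5, 24.6; 2.00: 43.1, 28.7; 3.00: 49.1, 32.8; 4.00: 51.0, 36.2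
- elm (time / min: left-handed product / %, right-handed product / %): 0.667: 23.8, 15.4; 1.33: 35.3, 22.3; 2.00: 42.8, 27.9; 2.50: 45.0, 28.5; 3.00: 49.4, 32.1; 4.00: 52.3, 35.4

(readings scatter by 1 percentage point)

1. left-handed product and right-handed product together, in percent of the left-handed substrate and right-handed substrate charged together, at 5.0 min
2. excess of left-handed product over right-handed product in the product at 5.0 min
3. whether the exchange between left-handed substrate and right-handed substrate keeps pace with the reaction: how far the product's excess at 5.0 min gets from its value without exchange to its value with instant exchange (above 80% keeps pace, below 20% hardly takes part, else lags behind)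

- reagent is single-handed; left-handed substrate and right-handed substrate are mirror images of each other, charged as a racemate, each of them at the stated concentration
- what was read earlier has a scatter of 1 percentage point, one standard deviation
- an excess is the difference of the two amounts in percent of their sum
- an excess is below zero if the other one leads
- the handed part of reagent does not stay in what it makes, so the products of the two hands are mirror images too

I count two factors that slow the rate: the share of substrate left and the share of reagent left, one reagent going with each substrate. In the cedar run at 4.00 min I reckon these from the readings as 12.8% and 41.9%, so by these two factors the rate is down to 5.36% of its start.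

To carry this slowing through the whole curve, I replace the two hands by one mean hand. In that picture the logarithm of reagent share over substrate share grows straight in time, and its growth per minute, divided by the reagent surplus [reagent] − [left-handed substrate] − [right-handed substrate], is a constant. At 4.00 min the cedar run gives 0.370 /M/min, and the elm run gives 0.380 /M/min. I carry their mean, 0.375 /M/min, the mean rate constant.

For this flask, over 5.0 min, it gives me 91.3%, with the rate down to 3.42% of its start. To check the error of the mean, I take the cedar reading at 1.33 min instead. It gives 0.424 /M/min and so 93.0%, a shift of 1.7 percentage points.

The forecast says 91%, an excess of 18.5%, and lags behind: “lagging, though near the boundary”.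

    reagent + left-handed substrate → left-handed product (k = 0.00845 /M/s)
    reagent + right-handed substrate → right-handed product (k = 0.00450 /M/s)
    left-handed substrate + racemization catalyst ⇌ right-handed substrate + racemization catalyst, rate k3*[racemization catalyst]*[left-handed substrate] forward; the back reaction follows from the equilibrium constant (k = 0.240 /M/s)
    reagent → decomposition product (k = 4.91 × 10⁻⁵ /s)
    2 racemization catalyst → spent catalyst (k = 0.422 /M/s)

The flask gives 90.4%, less than my 91.3%, and an excess of 15.7%, less than the forecast's 18.5%. In this flask the exchange lags behind at 36% of the way, and the forecast's call would be wrong with a share under 20% or over 80%. In a neighbouring flask with 0.96 M of reagent, less than the 1.60 M of substrate, reagent is the limiting reagent and the surplus is −0.640 M. The same 0.375 /M/min gives 51.2% under a ceiling of 60.0%. That neighbour gives 51.1%, with 14.3% of its reagent left.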